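**Plan**

1. Retrosynthetic cuts, in order: both palmitate ester C–O bonds; C11'=C12' and C11=C12 (two Wittig unions, C15 + C10 + C15); C6–C7 at the beta ring (Stille); C9'–C10' and C7'=C8' of the epsilon side chain (Grignard addition, cross-metathesis); last, the ring bond C1'–C6'.
2. Enabling feature: in the epsilon ring the oxygen-bearing C3' is joined through C2'H2 and the gem-dimethyl carbon C1' to C6', which carries the exocyclic C7'=C8' bond. The array O–C3'–C2'–C1'–C6'–C7'=C8' is the footprint of an oxy-Cope shift, so the ring can be closed by forming C1'–C6' while a C3'–C8' bond of an older six-membered ring is cut.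
3. Forward, epsilon half: (R)-3-methylcyclohexanone is turned into a cyclohex-3-enol that carries a 2-methylpropenyl group; its [3,3] shift transposes the old ring into the epsilon ring. This is the only ring closed in the route, since the beta ring is bought as (4R,6R)-actinol. Dehydrogenation, reduction and side-chain growth give the epsilon C15 phosphonium salt.
4. Forward, chain: beta C15 salt + C10 dialdehyde give the C25 aldehyde; Wittig reaction with the epsilon C15 salt gives lutein; double palmitoylation gives helenien.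
5. Stereochemistry: C6' comes by relay from the methyl-bearing carbon of the starting ketone (first to the carbinol carbon, then to C6' in the sigmatropic shift), after which that carbon becomes the sp2 carbon C5'. C3' comes from a Corey–Bakshi–Shibata reduction, C3 from actinol. The E double bonds come from metathesis, Stille coupling with retention, and Wittig reactions followed by thermal equilibration.

Key step: step 4

**Route**

Step 1
Reactants: 1 (R)-3-methylcyclohexan-1-one
Product: 2 (R)-5-methylcyclohex-2-en-1-one
Conditions: Pd(OCOCF3)2 (5 mol%), DMSO (10 mol%), O2 (1 atm), AcOH, 80 °C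
Reagents that add atoms: none
Why: Aerobic dehydrogenation through a divalent palladium enolate and beta-hydride elimination (the catalytic relative of the Saegusa–Ito oxidation) should occur mainly on the less hindered C6 side and leaves the stereocenter untouched; the achiral 3-methylcyclohex-2-enone formed on the other side can be removed by chromatography.

Step 2
Reactants: 2 (R)-5-methylcyclohex-2-en-1-one
Product: 4 (S)-5-methylcyclohex-3-en-1-one, via potassium dienolate 3 (not isolated)
Conditions: KOt-Bu (1.2 equiv), t-BuOH/THF, 0 °C; inverse quench into AcOH/THF at −78 °C; used at once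
Reagents that add atoms: none
Why: Equilibrating gamma-deprotonation gives the extended dienolate, whose kinetic protonation at the alpha-carbon delivers the beta,gamma-unsaturated ketone (deconjugative protonation of a dienolate) without touching the methyl-bearing stereocenter.

Step 3
Reactants: 4 (S)-5-methylcyclohex-3-en-1-one
Product: 5 (1S,5S)-5-methyl-1-(2-methylprop-1-en-1-yl)cyclohex-3-en-1-ol
Conditions: 2-methylprop-1-en-1-ylmagnesium bromide (1.5 equiv), anhydrous CeCl3 (1.5 equiv), THF, −78 °C; aq. NH4Cl; chromatography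
Reagents that add atoms: 2-methylprop-1-en-1-ylmagnesium bromide, CC(C)=C[Mg]Br
Why: The weakly basic organocerium reagent adds 1,2 to the easily enolised ketone without bringing the double bond back into conjugation, and axial attack on the half-chair that keeps the methyl group equatorial should place the alkenyl group trans to the methyl group, so that the methyl-bearing carbon sets the carbinol carbon; the minor cis isomer is removed by chromatography.

Step 4
Reactants: 5 (1S,5S)-5-methyl-1-(2-methylprop-1-en-1-yl)cyclohex-3-en-1-ol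
Product: 8 (4S,5S)-4-ethenyl-3,3,5-trimethylcyclohexan-1-one, via potassium alkoxide 6 (not isolated), via potassium enolate 7 (not isolated)
Conditions: KH (1.5 equiv), 18-crown-6 (1.5 equiv), THF, 0 °C then 66 °C; AcOH (1.6 equiv) in THF at −78 °C
Reagents that add atoms: none
Why: Deprotonation gives alkoxide 6, whose charge-accelerated [3,3]-sigmatropic shift (closest known reaction type: the anionic oxy-Cope rearrangement of 3-oxido-1,5-dienes, here of the 1-alkenylcycloalk-3-en-1-olate class) forms the C1'–C6' bond between the dimethyl-substituted alkenyl terminus and the remote ring-alkene carbon while the bond from the carbinol carbon to the ring CH2 breaks, so that the old ring is cut open and its C5–C6 unit becomes the exocyclic C7'=C8' vinyl group. The epsilon ring is thus closed as a ring transposition through a six-centre, boat-like (bicyclo[2.2.2]octane-like) transition state, the only geometry the cyclic tether allows. The new stereocenter C6' is set by suprafacial delivery of the alkenyl terminus to the ring face on which it stands, that is by the carbinol configuration relayed from the methyl-bearing carbon in step 3, which should turn (1S,5S)-5 into the (4S)-ketone, the future 6'R center. The step needs the [3,3] closure to the six-membered ring rather than the [1,3] shift to an eight-membered ketone or heterolytic loss of an allyl anion; the axial alkenyl group held directly above C4 of the cyclohexene, with the trans methyl group equatorial, and the strain-free six-membered product should secure this, and even a detached allyl anion would stay tethered for Michael return to the same carbon. The quaternary carbon C1', the regiodefined enolate 7 and the vinyl handle all arise in this one event, and protonation gives ketone 8.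

Step 5
Reactants: 8 (4S,5S)-4-ethenyl-3,3,5-trimethylcyclohexan-1-one
Product: 9 (4R)-4-ethenyl-3,5,5-trimethylcyclohex-2-en-1-one
Conditions: 2-iodoxybenzoic acid (IBX, 2.0 equiv), toluene/DMSO 2:1, 70 °C
Reagents that add atoms: none
Why: IBX dehydrogenation of a ketone through its enol can only introduce the double bond between C5 and C6 of 8, because the other alpha-carbon adjoins the quaternary carbon, so the conjugated enone forms regiospecifically, the methyl-bearing stereocenter is erased as planned, and the vinyl-bearing one is not touched under these non-basic conditions.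

Step 6
Reactants: 9 (4R)-4-ethenyl-3,5,5-trimethylcyclohex-2-en-1-one
Product: 10 (1R,4R)-4-ethenyl-3,5,5-trimethylcyclohex-2-en-1-ol
Conditions: (S)-2-methyl-CBS-oxazaborolidine (20 mol%), catecholborane (1.5 equiv), toluene, −78 °C; MeOH, then water
Reagents that add atoms: none
Why: Corey–Bakshi–Shibata reduction under catalyst control, with the alkenyl arm of the enone acting as the large group, should deliver hydride to the face that gives the (1R) carbinol, trans to the vinyl-bearing center, while catecholborane at −78 °C leaves the vinyl group unhydroborated.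

Step 7
Reactants: 10 (1R,4R)-4-ethenyl-3,5,5-trimethylcyclohex-2-en-1-ol
Product: 11 (3E)-4-[(1R,4R)-4-hydroxy-2,6,6-trimethylcyclohex-2-en-1-yl]but-3-en-2-one [(3R,6R)-3-hydroxy-α-ionone]
Conditions: methyl vinyl ketone (5 equiv), second-generation Hoveyda–Grubbs catalyst RuCl2(H2IMes)(=CH-C6H4-2-O-i-Pr) (5 mol%), CH2Cl2, 40 °C
Reagents that add atoms: methyl vinyl ketone, C=CC(C)=O
Why: Olefin cross-metathesis of the monosubstituted alkene with the electron-poor enone partner should give the E-enone, the trisubstituted ring alkene being too hindered to enter the cycle and neither stereocenter being involved.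

Step 8
Reactants: 11 (3R,6R)-3-hydroxy-α-ionone
Product: 12 (1R,4R)-4-[(1E)-3-hydroxy-3-methylpenta-1,4-dien-1-yl]-3,5,5-trimethylcyclohex-2-en-1-ol (both epimers at the side-chain carbinol)
Conditions: vinylmagnesium bromide (3.5 equiv), THF, −40 to 0 °C; aq. NH4Cl
Reagents that add atoms: vinylmagnesium bromide, C=C[Mg]Br
Why: After deprotonation of the hydroxyl group, the vinyl Grignard reagent adds 1,2 to the enone carbonyl, as in the classical vinylation of ionones; the new tertiary carbinol center forms unselectively and becomes planar in step 9.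

Step 9
Reactants: 12 (1R,4R)-4-[(1E)-3-hydroxy-3-methylpenta-1,4-dien-1-yl]-3,5,5-trimethylcyclohex-2-en-1-ol
Product: 13 [(2E,4E)-5-[(1R,4R)-4-hydroxy-2,6,6-trimethylcyclohex-2-en-1-yl]-3-methylpenta-2,4-dien-1-yl]triphenylphosphonium bromide
Conditions: PPh3·HBr (1.1 equiv), MeOH, 0 °C to rt; crystallisation
Reagents that add atoms: triphenylphosphine hydrobromide, [Br-].[PH+](c1ccccc1)(c1ccccc1)c1ccccc1
Why: Acid ionises the tertiary doubly allylic alcohol to a pentadienyl cation that PPh3 captures at the unhindered terminal carbon (SN1 reaction with allylic transposition), giving the conjugated 2E,4E salt, which should crystallise; the secondary ring alcohol ionises far more slowly.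

Step 10
Reactants: 14 (4R,6R)-4-hydroxy-2,2,6-trimethylcyclohexan-1-one [(4R,6R)-actinol]
Product: 15 (4R,6R)-2,2,6-trimethyl-4-(triethylsilyloxy)cyclohexan-1-one
Conditions: Et3SiCl (1.2 equiv), imidazole (2 equiv), DMF, 0 °C to rt
Reagents that add atoms: chlorotriethylsilane, CC[Si](Cl)(CC)CC
Why: Silylation of the secondary alcohol with a silyl chloride and imidazole masks the hydroxyl group for the enolate chemistry; no stereocenter is involved.

Step 11
Reactants: 15 (4R,6R)-2,2,6-trimethyl-4-(triethylsilyloxy)cyclohexan-1-one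
Product: 17 (4R)-2,6,6-trimethyl-4-(triethylsilyloxy)cyclohex-1-en-1-yl trifluoromethanesulfonate, via lithium enolate 16 (not isolated)
Conditions: LiN(i-Pr)2 (1.2 equiv), THF, −78 to 0 °C; PhNTf2 (1.2 equiv), 0 °C to rt
Reagents that add atoms: N-phenylbis(trifluoromethanesulfonimide), O=S(=O)(N(c1ccccc1)S(=O)(=O)C(F)(F)F)C(F)(F)F
Why: Only C6 carries an alpha-hydrogen, so deprotonation gives a single enolate, which is O-sulfonylated by the triflimide to the tetrasubstituted enol triflate; C6 becomes planar and C4, the future C3, is untouched.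

Step 12
Reactants: 18 (2E)-3-methylpent-2-en-4-yn-1-ol
Product: 19 (2E,4E)-3-methyl-5-(tributylstannyl)penta-2,4-dien-1-ol
Conditions: Bu3SnH (1.1 equiv), PdCl2(PPh3)2 (2 mol%), THF, 0 °C
Reagents that add atoms: tributyltin hydride, CCCC[SnH](CCCC)CCCC
Why: Palladium-catalysed syn-hydrostannation of the terminal alkyne places tin on the terminal carbon and gives the E-alkenylstannane; the internal regioisomer, if formed, is removed by chromatography.

Step 13
Reactants: 17 (4R)-2,6,6-trimethyl-4-(triethylsilyloxy)cyclohex-1-en-1-yl trifluoromethanesulfonate; 19 (2E,4E)-3-methyl-5-(tributylstannyl)penta-2,4-dien-1-ol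
Product: 20 (2E,4E)-3-methyl-5-[(4R)-2,6,6-trimethyl-4-(triethylsilyloxy)cyclohex-1-en-1-yl]penta-2,4-dien-1-ol
Conditions: Pd2(dba)3 (2.5 mol%), AsPh3 (20 mol%), NMP, 50 °C
Reagents that add atoms: none
Why: Stille coupling of the hindered enol triflate with the alkenylstannane, with a weakly donating arsine ligand in a polar solvent to speed transmetalation, forms the C6–C7 bond with retention of both double-bond geometries.

Step 14
Reactants: 20 (2E,4E)-3-methyl-5-[(4R)-2,6,6-trimethyl-4-(triethylsilyloxy)cyclohex-1-en-1-yl]penta-2,4-dien-1-ol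
Product: 21 [(2E,4E)-5-[(4R)-4-hydroxy-2,6,6-trimethylcyclohex-1-en-1-yl]-3-methylpenta-2,4-dien-1-yl]triphenylphosphonium bromide
Conditions: PPh3·HBr (1.2 equiv), MeOH, rt; crystallisation
Reagents that add atoms: triphenylphosphine hydrobromide, [Br-].[PH+](c1ccccc1)(c1ccccc1)c1ccccc1
Why: Ionisation of the allylic alcohol to a trienyl cation and capture by PPh3 at the primary carbon (SN1 reaction) gives the C15 phosphonium salt, and the acidic methanol cleaves the triethylsilyl ether in the same operation.

Step 15
Reactants: 21 beta C15 phosphonium bromide; 22 (2E,4E,6E)-2,7-dimethylocta-2,4,6-trienedial (2.5 equiv)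
Product: 24 (3R)-3-hydroxy-12'-apo-β-caroten-12'-al, via phosphorus ylide 23 (not isolated)
Conditions: NaOMe (1.1 equiv), MeOH/CH2Cl2, 0 °C to rt, dark; then EtOAc, reflux
Reagents that add atoms: none
Why: Wittig reaction of the semi-stabilised ylide with an excess of the symmetrical dialdehyde should stop after one olefination, because the product aldehyde is deactivated by the longer polyene, and the E/Z mixture at the new C11=C12 bond is equilibrated thermally to E.

Step 16
Reactants: 13 epsilon C15 phosphonium bromide; 24 (3R)-3-hydroxy-12'-apo-β-caroten-12'-al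
Product: 26 (3R,3'R,6'R)-β,ε-carotene-3,3'-diol (lutein), via phosphorus ylide 25 (not isolated)
Conditions: NaOMe (1.2 equiv), MeOH/CH2Cl2, 0 °C to rt, dark, argon; then EtOAc, reflux; crystallisation
Reagents that add atoms: none
Why: Wittig reaction joins the two halves at C11'=C12'; the stereocenters lie far from the reacting centers, and heating equilibrates the new double bond to E before crystallisation.

Step 17
Reactants: 26 lutein; 27 hexadecanoyl chloride (palmitoyl chloride, 3 equiv)
Product: 28 helenien, (3R,3'R,6'R)-β,ε-carotene-3,3'-diyl dihexadecanoate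
Conditions: pyridine (6 equiv), DMAP (10 mol%), CH2Cl2, 0 °C to rt, dark
Reagents that add atoms: none
Why: Acylation of both secondary hydroxyl groups through the N-acylpyridinium ion breaks no C–O bond of the carotenoid, so the configurations at C3 and C3' are kept, and the basic medium protects the acid-labile allylic ester.

**Compound list**

1 | (R)-3-methylcyclohexan-1-one | C[C@@H]1CCCC(=O)C1 | starting material
2 | (R)-5-methylcyclohex-2-en-1-one | C[C@@H]1CC=CC(=O)C1 | intermediate
3 | potassium (S)-5-methylcyclohexa-1,3-dien-1-olate | C[C@@H]1C=CC=C([O-])C1.[K+] | intermediate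
4 | (S)-5-methylcyclohex-3-en-1-one | C[C@@H]1C=CCC(=O)C1 | intermediate
5 | (1S,5S)-5-methyl-1-(2-methylprop-1-en-1-yl)cyclohex-3-en-1-ol | C[C@@H]1C=CC[C@@](O)(C=C(C)C)C1 | intermediate
6 | potassium (1S,5S)-5-methyl-1-(2-methylprop-1-en-1-yl)cyclohex-3-en-1-olate | C[C@@H]1C=CC[C@@]([O-])(C=C(C)C)C1.[K+] | intermediate
7 | potassium (4S,5S)-4-ethenyl-3,3,5-trimethylcyclohex-1-en-1-olate | C=C[C@H]1[C@@H](C)CC([O-])=CC1(C)C.[K+] | intermediate
8 | (4S,5S)-4-ethenyl-3,3,5-trimethylcyclohexan-1-one | C=C[C@H]1[C@@H](C)CC(=O)CC1(C)C | intermediate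
9 | (4R)-4-ethenyl-3,5,5-trimethylcyclohex-2-en-1-one | C=C[C@H]1C(C)=CC(=O)CC1(C)C | intermediate
10 | (1R,4R)-4-ethenyl-3,5,5-trimethylcyclohex-2-en-1-ol | C=C[C@H]1C(C)=C[C@H](O)CC1(C)C | intermediate
11 | (3E)-4-[(1R,4R)-4-hydroxy-2,6,6-trimethylcyclohex-2-en-1-yl]but-3-en-2-one, (3R,6R)-3-hydroxy-α-ionone | CC(=O)/C=C/[C@H]1C(C)=C[C@H](O)CC1(C)C | intermediate
12 | (1R,4R)-4-[(1E)-3-hydroxy-3-methylpenta-1,4-dien-1-yl]-3,5,5-trimethylcyclohex-2-en-1-ol, both epimers at the side-chain carbinol | C=CC(C)(O)/C=C/[C@H]1C(C)=C[C@H](O)CC1(C)C | intermediate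
13 | [(2E,4E)-5-[(1R,4R)-4-hydroxy-2,6,6-trimethylcyclohex-2-en-1-yl]-3-methylpenta-2,4-dien-1-yl]triphenylphosphonium bromide | C/C(=C\C[P+](c2ccccc2)(c3ccccc3)c4ccccc4)/C=C/[C@H]1C(C)=C[C@H](O)CC1(C)C.[Br-] | intermediate
14 | (4R,6R)-4-hydroxy-2,2,6-trimethylcyclohexan-1-one, (4R,6R)-actinol | O[C@@H]1C[C@@H](C)C(=O)C(C)(C)C1 | starting material
15 | (4R,6R)-2,2,6-trimethyl-4-(triethylsilyloxy)cyclohexan-1-one | CC[Si](CC)(CC)O[C@@H]1C[C@@H](C)C(=O)C(C)(C)C1 | intermediate
16 | lithium (4R)-2,6,6-trimethyl-4-(triethylsilyloxy)cyclohex-1-en-1-olate | CC[Si](CC)(CC)O[C@@H]1CC(C)=C(O[Li])C(C)(C)C1 | intermediate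
17 | (4R)-2,6,6-trimethyl-4-(triethylsilyloxy)cyclohex-1-en-1-yl trifluoromethanesulfonate | CC[Si](CC)(CC)O[C@@H]1CC(C)=C(OS(=O)(=O)C(F)(F)F)C(C)(C)C1 | intermediate
18 | (2E)-3-methylpent-2-en-4-yn-1-ol | C#C/C(C)=C/CO | starting material
19 | (2E,4E)-3-methyl-5-(tributylstannyl)penta-2,4-dien-1-ol | CCCC[Sn](CCCC)(CCCC)/C=C/C(C)=C/CO | intermediate
20 | (2E,4E)-3-methyl-5-[(4R)-2,6,6-trimethyl-4-(triethylsilyloxy)cyclohex-1-en-1-yl]penta-2,4-dien-1-ol | CC[Si](CC)(CC)O[C@@H]1CC(C)=C(/C=C/C(C)=C/CO)C(C)(C)C1 | intermediate
21 | [(2E,4E)-5-[(4R)-4-hydroxy-2,6,6-trimethylcyclohex-1-en-1-yl]-3-methylpenta-2,4-dien-1-yl]triphenylphosphonium bromide | O[C@@H]1CC(C)=C(/C=C/C(C)=C/C[P+](c2ccccc2)(c3ccccc3)c4ccccc4)C(C)(C)C1.[Br-] | intermediate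
22 | (2E,4E,6E)-2,7-dimethylocta-2,4,6-trienedial | O=C/C(C)=C/C=C/C=C(C)/C=O | starting material
23 | [(2E,4E)-5-[(4R)-4-hydroxy-2,6,6-trimethylcyclohex-1-en-1-yl]-3-methylpenta-2,4-dien-1-ylidene]triphenylphosphorane | O[C@@H]1CC(C)=C(/C=C/C(C)=C/C=P(c2ccccc2)(c3ccccc3)c4ccccc4)C(C)(C)C1 | intermediate
24 | (3R)-3-hydroxy-12'-apo-β-caroten-12'-al | O[C@@H]1CC(C)=C(/C=C/C(C)=C/C=C/C(C)=C/C=C/C=C(C)/C=O)C(C)(C)C1 | intermediate
25 | [(2E,4E)-5-[(1R,4R)-4-hydroxy-2,6,6-trimethylcyclohex-2-en-1-yl]-3-methylpenta-2,4-dien-1-ylidene]triphenylphosphorane | C/C(=C\C=P(c2ccccc2)(c3ccccc3)c4ccccc4)/C=C/[C@H]1C(C)=C[C@H](O)CC1(C)C | intermediate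
26 | (3R,3'R,6'R)-β,ε-carotene-3,3'-diol, lutein | O[C@@H]1CC(C)=C(/C=C/C(C)=C/C=C/C(C)=C/C=C/C=C(C)/C=C/C=C(C)/C=C/[C@H]2C(C)=C[C@H](O)CC2(C)C)C(C)(C)C1 | intermediate
27 | hexadecanoyl chloride, palmitoyl chloride | CCCCCCCCCCCCCCCC(=O)Cl | starting material
28 | helenien, (3R,3'R,6'R)-β,ε-carotene-3,3'-diyl dihexadecanoate | CCCCCCCCCCCCCCCC(=O)O[C@@H]1CC(C)=C(/C=C/C(C)=C/C=C/C(C)=C/C=C/C=C(C)/C=C/C=C(C)/C=C/[C@H]2C(C)=C[C@H](OC(=O)CCCCCCCCCCCCCCC)CC2(C)C)C(C)(C)C1 | target

**Count and risks**

Total step count: 17. Longest linear sequence: 11 steps (steps 1 to 9, then 16 and 17).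

Three steps most likely to fail:

Step 4. The alkoxide may cleave heterolytically into an enone and an allyl anion that does not return to the right carbon, or it may undergo the [1,3] shift to an eight-membered ketone instead of the [3,3] shift. The fallback leaves the anionic manifold. It sets out from 5: silylation with Me3SiCl and imidazole would give (1S,5S)-5-methyl-1-(2-methylprop-1-en-1-yl)-1-(trimethylsilyloxy)cyclohex-3-ene F1. A neutral thermal siloxy-Cope rearrangement of F1 in a flow tube at about 320 °C with short contact time, a concerted gas-phase process in which no ion pair can separate, would give trimethyl{[(4S,5S)-4-ethenyl-3,3,5-trimethylcyclohex-1-en-1-yl]oxy}silane F2. Mild aqueous acid hydrolysis of F2 comes back to the route at ketone 8.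

Step 2. The beta,gamma-unsaturated ketone may slip back into conjugation during quench and isolation, and the dienolate may add to unreacted enone. The fallback replaces the protonation by a reductive deconjugation. It sets out from 2: isopropenyl acetate with TsOH would give (S)-5-methylcyclohexa-1,3-dien-1-yl acetate F3. NaBH4 in EtOH removes the acetyl group, lets the dienol ketonise at the alpha-carbon and reduces the unconjugated ketone at once, which would give (5S)-5-methylcyclohex-3-en-1-ol F4 as a mixture of carbinol epimers. Dess–Martin oxidation of F4 under buffered, non-basic conditions comes back to the route at 4.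

Step 9. The pentadienyl cation sits next to the C6' hydrogen, so proton loss to a retro-type triene, or ionisation of the allylic ring hydroxyl, may compete with capture by PPh3. The fallback reverses the polarity of the last union. It sets out from 11 and uses 24: Horner–Wadsworth–Emmons reaction of 11 with diethyl cyanomethylphosphonate and NaH would give (2E,4E)-5-[(1R,4R)-4-hydroxy-2,6,6-trimethylcyclohex-2-en-1-yl]-3-methylpenta-2,4-dienenitrile F5. Reduction with i-Bu2AlH and hydrolysis would give (2E,4E)-5-[(1R,4R)-4-hydroxy-2,6,6-trimethylcyclohex-2-en-1-yl]-3-methylpenta-2,4-dienal F6. In parallel, NaBH4 reduction of 24 would give (3R)-3-hydroxy-12'-apo-β-caroten-12'-ol F7, and PPh3·HBr would turn it into [(3R)-3-hydroxy-12'-apo-β-caroten-12'-yl]triphenylphosphonium bromide F8, whose cation has no epsilon-type C–H next to it. Wittig reaction of F8 with F6 (NaOMe) comes back to the route at lutein 26.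

**Further compounds**

F1 | step 4 | (1S,5S)-5-methyl-1-(2-methylprop-1-en-1-yl)-1-(trimethylsilyloxy)cyclohex-3-ene | C[C@@H]1C=CC[C@@](O[Si](C)(C)C)(C=C(C)C)C1
F2 | step 4 | trimethyl{[(4S,5S)-4-ethenyl-3,3,5-trimethylcyclohex-1-en-1-yl]oxy}silane | C=C[C@H]1[C@@H](C)CC(O[Si](C)(C)C)=CC1(C)C
F3 | step 2 | (S)-5-methylcyclohexa-1,3-dien-1-yl acetate | C[C@@H]1C=CC=C(OC(C)=O)C1
F4 | step 2 | (5S)-5-methylcyclohex-3-en-1-ol, both carbinol epimers | C[C@@H]1C=CCC(O)C1
F5 | step 9 | (2E,4E)-5-[(1R,4R)-4-hydroxy-2,6,6-trimethylcyclohex-2-en-1-yl]-3-methylpenta-2,4-dienenitrile | N#C/C=C(C)/C=C/[C@H]1C(C)=C[C@H](O)CC1(C)C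
F6 | step 9 | (2E,4E)-5-[(1R,4R)-4-hydroxy-2,6,6-trimethylcyclohex-2-en-1-yl]-3-methylpenta-2,4-dienal | O=C/C=C(C)/C=C/[C@H]1C(C)=C[C@H](O)CC1(C)C
F7 | step 9 | (3R)-3-hydroxy-12'-apo-β-caroten-12'-ol | O[C@@H]1CC(C)=C(/C=C/C(C)=C/C=C/C(C)=C/C=C/C=C(C)/CO)C(C)(C)C1
F8 | step 9 | [(3R)-3-hydroxy-12'-apo-β-caroten-12'-yl]triphenylphosphonium bromide | O[C@@H]1CC(C)=C(/C=C/C(C)=C/C=C/C(C)=C/C=C/C=C(C)/C[P+](c2ccccc2)(c3ccccc3)c4ccccc4)C(C)(C)C1.[Br-]
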